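All constants were chosen freely; what happens was integrated by code.

By the steps listed, no more than 70.0% of the substrate can become target, for the reagent in the second phase, the limiting reagent, is charged at 0.700 equiv.

    reagent in the reaction phase ⇌ reagent in the second phase, rate k1*([reagent in the reaction phase] - [reagent in the second phase]/K1) per volume of the first phase (K1 = 2.22, k1 = 0.420 h⁻¹)
    substrate + reagent in the reaction phase ⇌ target (K2 = 51 L mol⁻¹, k2 = 22.4 L mol⁻¹ h⁻¹)
    target ⇌ product in the second phase, rate k3*([target] - [product in the second phase]/K3) per volume of the first phase (K3 = 0.347, k3 = 0.534 h⁻¹)
    target → decomposed product (k4 = 0.525 h⁻¹)

substrate 20 mM; reagent in the second phase 0.700 equiv; time 5.0 h; volume of the second phase over the first 1.0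

- how much target and product in the second phase together there is at 5.0 h, in percent of the substrate charged
- part of the substrate charged that has reacted at 5.0 h

- target is meant together with its product in the second phase
- in the second phase: reagent in the second phase, product in the second phase; everything else is in the first
- charges count per volume of the first phase; a concentration in a rate is the amount of a species over the volume of its own phase; every rate counts per litre of the first phase
- run time (flask): 5.0 h

My own reckoning treats target as steady: reaction-phase target is made at k2 times substrate times reagent in the reaction phase, and is lost at 0.439 h⁻¹ backward plus 0.525 h⁻¹ to decomposed product, while the second phase holds a further 0.347 of it. That gives the standing ratio 31.3 L mol⁻¹: multiplied by the reagent level and the fraction of substrate left, it gives target and its second-phase product as a fraction of the substrate charged.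

The reagent level follows from release matching return plus net use, which is 0.544 of the forward rate, the share of target that decomposes. With nothing spent, the level is 3.10 mM, so the first answer is 9.72%. Allowing 2.21 h for the build-up and adding the reckoned decomposition, the estimate of substrate spent is 20.3%. Put back in, this gives 2.34 mM of reagent, 5.84% for y and 12.2% for cv.

The forecast stands higher than this reckoning, at 6.6% and 14.7%, on these grounds: “Decomposition at a rate similar to the reverse step, together with weak extraction into the second phase, keeps the target plus its extracted form” to about 1.3 mM.

The flask gives 6.52% and 14.7%.

In this flask at 5.00 h, the step from substrate and reagent to target, taken by itself and both ways together, has a relaxation half-life of 0.789 h, short against the 5.0 h of the run, and reaction-phase target is made 1.04 times as fast as it is used up, passage into its other forms counted as use. On this flask's readings of 2.57 mM of reagent in the reaction phase and 85.3% of substrate left, the standing ratio gives 6.86%, and the flask holds 6.52%. On the neighbour flask with 12 mM of substrate, its 1.81 mM and 89.6% give 5.08%, and that flask holds 4.69%.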